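**Plan**

- Atom numbers follow the 2H-chromene skeleton (O1, C2, C3, C4, C4a, C5–C8, C8a). The target has no stereocentre.
- Retrosynthesis: the C7 phenol is masked as an acetate, the C3=C4 double bond goes back to a chroman, the 1,2-diketone goes back to a diarylalkyne, and ring A is then cut at C6–C7, C4a–C5 and C7–C8.
- The feature that permits this cut is the pattern on ring A: a free hydroxyl on C7 and a methoxy on C5 on either side of the carbon-bearing C6, with O1 on C8a and the C4 methylene on C4a. A ketene carbonyl supplies C7–OH, a methoxyalkyne supplies C5–OMe and C6 with its side chain, and a 6-methyl-dihydropyran supplies C4a, C8a and C8 with the pyran ring already closed.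
- Forward: the dihydropyran ring is made first (prenylation and O-cyclisation of ethyl acetoacetate); the methoxy diyne is joined from a bromoalkyne and methoxyacetylide; ring A is closed by vinylketene–ynol ether benzannulation; then the alkyne is oxidised, the chroman dehydrogenated and the phenol released.
- Stereochemistry: none has to be set. The two transient stereocentres (C2 of the alkylated keto ester and the spiro carbon of the cyclobutenone) are racemic and disappear.

Key step: step 7

Remark: 5-methylhex-4-enoic acid, ethoxyacetylene, (E)-1-chloro-2-iodoethene and 4-iodoanisole, which occur only in fallbacks, are taken as purchasable.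

**Route**

Step 1
Reactants: 1 ethyl acetoacetate; 2 prenyl bromide (1-bromo-3-methylbut-2-ene)
Product: 3 ethyl 2-acetyl-5-methylhex-4-enoate (racemic)
Conditions: K2CO3, acetone, reflux (1 in slight excess)
Reagents that add atoms: none
Why: The doubly stabilised enolate of the β-keto ester is C-alkylated by the primary allylic bromide in an SN2 reaction (acetoacetic ester alkylation), and a small excess of 1 should suppress dialkylation.

Step 2
Reactants: 3 ethyl 2-acetyl-5-methylhex-4-enoate
Product: 4 ethyl 2,2,6-trimethyl-3,4-dihydro-2H-pyran-5-carboxylate
Conditions: TfOH (5 mol %), CH2Cl2, 0 °C → rt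
Reagents that add atoms: none
Why: Markovnikov protonation of the trisubstituted alkene gives a tertiary cation that is captured by the enol oxygen of the ketone in a six-membered closure (acid-catalysed intramolecular hydroalkoxylation of a 2-prenyl-1,3-dicarbonyl compound), which places the methyl group on C6 and the ester on C5 of the dihydropyran.

Step 3
Reactants: 4 ethyl 2,2,6-trimethyl-3,4-dihydro-2H-pyran-5-carboxylate
Product: 6 2,2,6-trimethyl-3,4-dihydro-2H-pyran-5-carboxylic acid, via potassium carboxylate 5 (not isolated)
Conditions: KOH, EtOH/H2O, 70 °C; then 1 M HCl to pH 3–4, 0 °C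
Reagents that add atoms: potassium hydroxide, [K+].[OH-]
Why: Hydroxide attacks the ester carbonyl in an ordinary saponification, the ring enol ether being inert to base, and brief cold acidification should liberate the β-alkoxyacrylic acid before the enol ether can hydrolyse.

Step 4
Reactants: 6 2,2,6-trimethyl-3,4-dihydro-2H-pyran-5-carboxylic acid
Product: 7 2,2,6-trimethyl-3,4-dihydro-2H-pyran-5-carbonyl chloride
Conditions: (COCl)2, DMF (cat.), CH2Cl2, 0 °C → rt; volatiles removed, used crude
Reagents that add atoms: oxalyl chloride, O=C(Cl)C(=O)Cl
Why: The chloroiminium salt formed from oxalyl chloride and DMF activates the acid for substitution by chloride (Vilsmeier-type acid chloride formation) with only gaseous by-products, and the donor oxygen in the β-position makes this acid chloride a tame, vinylogous chloroformate that can be used crude.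

Step 5
Reactants: 8 4-ethynylanisole
Product: 9 1-(bromoethynyl)-4-methoxybenzene
Conditions: NBS, AgNO3 (10 mol %), acetone, rt
Reagents that add atoms: N-bromosuccinimide, O=C1CCC(=O)N1Br
Why: AgNO3-catalysed electrophilic bromination of the terminal alkyne C–H by NBS is the standard route to 1-bromoalkynes and should leave the anisole ring untouched at room temperature.

Step 6
Reactants: 10 chloroacetaldehyde dimethyl acetal (2-chloro-1,1-dimethoxyethane); 9 1-(bromoethynyl)-4-methoxybenzene
Product: 13 1-methoxy-4-(4-methoxyphenyl)buta-1,3-diyne, via lithium methoxyacetylide 11 (not isolated), via methoxyethynylcopper 12 (not isolated)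
Conditions: Et2NH, n-BuLi (3 equiv each), THF, 0 °C; 10, 0 °C; CuI (1 equiv), −20 °C; 9, pyridine, −20 °C → rt; product kept cold and used promptly
Reagents that add atoms: none
Why: LiNEt2 removes methanol and then HCl from 10 and metalates the resulting methoxyacetylene, CuI turns the lithium acetylide into the monovalent copper acetylide, and this substitutes the bromide of 9 at the sp carbon (Cadiot–Chodkiewicz-type coupling with a preformed copper acetylide), so that the ynol ether never meets the aqueous amine medium of the catalytic variant.

Step 7
Reactants: 7 2,2,6-trimethyl-3,4-dihydro-2H-pyran-5-carbonyl chloride; 13 1-methoxy-4-(4-methoxyphenyl)buta-1,3-diyne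
Product: 18 5-methoxy-6-[(4-methoxyphenyl)ethynyl]-2,2-dimethylchroman-7-ol, via vinylketene 14 (not isolated), via spirocyclobutenone 15 (not isolated), via dienylketene 16 (not isolated), via cyclohexadienone 17 (not isolated)
Conditions: 13 (1.2 equiv), Et3N (2.5 equiv), toluene, 40 °C, 7 added over 2 h; then 110 °C
Reagents that add atoms: none
Why: Proposed new method: Et3N removes HCl from 7 through the C6 methyl group (1,4-dehydrochlorination) to give vinylketene 14, whose ketene C=C bond adds [2+2] to the methoxy-bearing triple bond of 13 to give spirocyclobutenone 15; on heating, conrotatory four-electron ring opening gives dienylketene 16, disrotatory six-electron closure gives dienone 17, and enolisation gives phenol 18. The closest known reaction types are the Danheiser benzannulation of vinylketenes with alkoxyalkynes, in which the vinylketene is normally released from a cyclobutenone or a diazo ketone, and the [2+2] addition of ketenes made from acid chlorides and Et3N to ethoxyacetylene; new here are the dehydrochlorination route to the vinylketene in the presence of the ynol ether and the conjugated diynyl ether as partner. Ring A is closed by the 6π electrocyclisation, which joins the former ketene carbon (C7) to the exocyclic methylene carbon (C8), after the [2+2]/ring-opening pair has made C6–C7 and C4a–C5. No stereocentre remains, since the spiro carbon of 15 is racemic, transient and ends as aromatic C4a. The regiochemistry needed (methoxy at C5, arylethynyl at C6, hydroxyl at C7) follows from the polarity of the ynol ether, whose β-carbon bonds to the electrophilic ketene carbon, and the chemoselectivity for the oxygen-substituted triple bond over the aryl-substituted one follows from its far greater nucleophilicity. Slow addition of 7 keeps the ketene concentration low against dimerisation, a slight excess of 13 leaves no acid chloride to acylate the new phenol, and the reversibility of the ring opening lets both modes of opening of 15 drain through the one geometry of 16 that can cyclise.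

Step 8
Reactants: 18 5-methoxy-6-[(4-methoxyphenyl)ethynyl]-2,2-dimethylchroman-7-ol
Product: 19 5-methoxy-6-[(4-methoxyphenyl)ethynyl]-2,2-dimethylchroman-7-yl acetate
Conditions: Ac2O, pyridine, DMAP (cat.), rt
Reagents that add atoms: acetic anhydride, CC(=O)OC(C)=O
Why: DMAP-catalysed O-acylation of the phenol is routine, and the acetate removes the nucleophilic hydroxyl that would otherwise add to the neighbouring alkyne (5-endo cyclisation to a benzofuran) once a metal activates the triple bond.

Step 9
Reactants: 19 5-methoxy-6-[(4-methoxyphenyl)ethynyl]-2,2-dimethylchroman-7-yl acetate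
Product: 20 5-methoxy-6-[2-(4-methoxyphenyl)-2-oxoacetyl]-2,2-dimethylchroman-7-yl acetate
Conditions: PdCl2 (10 mol %), DMSO, 120 °C
Reagents that add atoms: dimethyl sulfoxide, CS(C)=O
Why: Divalent palladium activates the diarylalkyne towards two successive oxygen transfers from DMSO, each releasing Me2S (PdCl2/DMSO oxidation of internal alkynes to 1,2-diketones), a reaction that is reliable for diarylalkynes and needs no water, so that the aryl acetate and the chroman methylene groups should survive.

Step 10
Reactants: 20 5-methoxy-6-[2-(4-methoxyphenyl)-2-oxoacetyl]-2,2-dimethylchroman-7-yl acetate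
Product: 21 5-methoxy-6-[2-(4-methoxyphenyl)-2-oxoacetyl]-2,2-dimethyl-2H-chromen-7-yl acetate
Conditions: DDQ (1.5 equiv), 1,4-dioxane, reflux
Reagents that add atoms: none
Why: DDQ abstracts hydride from the benzylic C4, where the cation is stabilised by the ortho oxygen substituents on C5 and C8a, and loss of a C3 proton gives the C3=C4 double bond (DDQ dehydrogenation of a 2,2-dimethylchroman), the quaternary C2 allowing no other alkene.

Step 11
Reactants: 21 5-methoxy-6-[2-(4-methoxyphenyl)-2-oxoacetyl]-2,2-dimethyl-2H-chromen-7-yl acetate
Product: 22 1-(7-hydroxy-5-methoxy-2,2-dimethyl-2H-chromen-6-yl)-2-(4-methoxyphenyl)ethane-1,2-dione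
Conditions: K2CO3 (0.2 equiv), MeOH, 0 °C
Reagents that add atoms: none
Why: Carbonate-catalysed methanolysis (transesterification) removes the aryl acetate quickly because the phenoxide is a good leaving group hydrogen-bonded to the adjacent ketone, and the low temperature and substoichiometric base should spare the 1,2-diketone.

**Compound list**

1 | ethyl acetoacetate | CCOC(=O)CC(C)=O | starting material
2 | prenyl bromide (1-bromo-3-methylbut-2-ene) | CC(C)=CCBr | starting material
3 | ethyl 2-acetyl-5-methylhex-4-enoate (racemic) | CCOC(=O)C(CC=C(C)C)C(C)=O | intermediate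
4 | ethyl 2,2,6-trimethyl-3,4-dihydro-2H-pyran-5-carboxylate | CCOC(=O)C1=C(C)OC(C)(C)CC1 | intermediate
5 | potassium 2,2,6-trimethyl-3,4-dihydro-2H-pyran-5-carboxylate (not isolated) | CC1=C(C(=O)[O-])CCC(C)(C)O1.[K+] | intermediate
6 | 2,2,6-trimethyl-3,4-dihydro-2H-pyran-5-carboxylic acid | CC1=C(C(=O)O)CCC(C)(C)O1 | intermediate
7 | 2,2,6-trimethyl-3,4-dihydro-2H-pyran-5-carbonyl chloride | CC1=C(C(=O)Cl)CCC(C)(C)O1 | intermediate
8 | 4-ethynylanisole | C#Cc1ccc(OC)cc1 | starting material
9 | 1-(bromoethynyl)-4-methoxybenzene | COc1ccc(C#CBr)cc1 | intermediate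
10 | chloroacetaldehyde dimethyl acetal (2-chloro-1,1-dimethoxyethane) | COC(CCl)OC | starting material
11 | lithium methoxyacetylide, LiC≡COMe (not isolated) | [Li]C#COC | intermediate
12 | (methoxyethynyl)copper, CuC≡COMe, a monovalent copper acetylide (not isolated) | COC#C[Cu] | intermediate
13 | 1-methoxy-4-(4-methoxyphenyl)buta-1,3-diyne | COC#CC#Cc1ccc(OC)cc1 | intermediate
14 | (6,6-dimethyl-2-methylideneoxan-3-ylidene)methanone, the vinylketene (not isolated) | O=C=C1CCC(C)(C)OC1=C | intermediate
15 | 3-methoxy-2-[(4-methoxyphenyl)ethynyl]-7,7-dimethyl-5-methylidene-6-oxaspiro[3.5]non-2-en-1-one (racemic, not isolated) | COC1=C(C#Cc2ccc(OC)cc2)C(=O)C13CCC(C)(C)OC3=C | intermediate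
16 | 3-(6,6-dimethyl-2-methylideneoxan-3-ylidene)-3-methoxy-2-[(4-methoxyphenyl)ethynyl]prop-1-en-1-one, the dienylketene with the ketenyl carbon cis to the methylidene-bearing ring carbon (not isolated) | O=C=C(C#Cc1ccc(OC)cc1)/C(OC)=C1\C(=C)OC(C)(C)CC1 | intermediate
17 | 5-methoxy-6-[(4-methoxyphenyl)ethynyl]-2,2-dimethyl-3,4-dihydro-2H-chromen-7(8H)-one (not isolated) | COC1=C(C#Cc2ccc(OC)cc2)C(=O)CC2=C1CCC(C)(C)O2 | intermediate
18 | 5-methoxy-6-[(4-methoxyphenyl)ethynyl]-2,2-dimethylchroman-7-ol | COc1ccc(C#Cc2c(O)cc3OC(C)(C)CCc3c2OC)cc1 | intermediate
19 | 5-methoxy-6-[(4-methoxyphenyl)ethynyl]-2,2-dimethylchroman-7-yl acetate | COc1ccc(C#Cc2c(OC(C)=O)cc3OC(C)(C)CCc3c2OC)cc1 | intermediate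
20 | 5-methoxy-6-[2-(4-methoxyphenyl)-2-oxoacetyl]-2,2-dimethylchroman-7-yl acetate | COc1ccc(C(=O)C(=O)c2c(OC(C)=O)cc3OC(C)(C)CCc3c2OC)cc1 | intermediate
21 | 5-methoxy-6-[2-(4-methoxyphenyl)-2-oxoacetyl]-2,2-dimethyl-2H-chromen-7-yl acetate | COc1ccc(C(=O)C(=O)c2c(OC(C)=O)cc3OC(C)(C)C=Cc3c2OC)cc1 | intermediate
22 | 1-(7-hydroxy-5-methoxy-2,2-dimethyl-2H-chromen-6-yl)-2-(4-methoxyphenyl)ethane-1,2-dione | COc1ccc(C(=O)C(=O)c2c(O)cc3OC(C)(C)C=Cc3c2OC)cc1 | target

**Step count**

Total steps: 11. Longest linear sequence: 9 steps (steps 1–4 and 7–11); the diyne branch (steps 5 and 6) joins at step 7.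

**Steps most likely to fail**

1. Step 7 (the step proposed as a new method). What may go wrong:
   - the ynol ether may be consumed by acylation with 7 or by protonation with triethylammonium chloride before any ketene is formed;
   - γ-deprotonation of the donor-substituted acid chloride may be sluggish;
   - the ketene may dimerise;
   - the new phenol may be O-acylated by remaining 7.

   The fallback keeps the disconnection but releases the same vinylketene 14 under neutral conditions, by thermal ring opening of a cyclobutenone, which is the established way of running this benzannulation. It sets out from diyne 13, replaces 7 by a cyclobutenone built from purchased 5-methylhex-4-enoic acid, and comes back to the route at phenol 18. The acid would be converted with oxalyl chloride into 5-methylhex-4-enoyl chloride F1. Et3N and ethoxyacetylene would then give, by [2+2] addition of the alkylketene, 3-ethoxy-4-(3-methylbut-2-en-1-yl)cyclobut-2-en-1-one F2. Dilute aqueous HCl would hydrolyse the vinylogous ester to 2-(3-methylbut-2-en-1-yl)cyclobutane-1,3-dione F3 (drawn as its enol). Catalytic TfOH would close the pyran ring as in step 2 to give 3,3-dimethyl-2-oxabicyclo[4.2.0]oct-1(6)-en-7-one F4. Heating F4 with 13 in toluene or xylene (110–140 °C) would open the four-membered ring to 14, and 15, 16 and 17 would follow as in step 7 to give 18.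

2. Step 6. What may go wrong:
   - halogen–copper exchange between 12 and 9 may scramble the partners and lead to homocoupling;
   - conversion of 10 into the acetylide may be incomplete;
   - the electron-rich diyne may polymerise on concentration.

   The fallback builds the second triple bond by elimination instead of joining two alkynes, so the two halves cannot scramble. It sets out from chloroacetal 10 by way of lithium methoxyacetylide 11, uses purchased 4-iodoanisole in place of bromoalkyne 9, and comes back at diyne 13. Acetylide 11 would be transmetalated with ZnCl2 to (methoxyethynyl)zinc chloride F5. This would be coupled with (E)-1-chloro-2-iodoethene under Pd(PPh3)4 (zerovalent palladium, Negishi coupling at the C–I bond) to give (E)-1-chloro-4-methoxybut-1-en-3-yne F6. Two equivalents of LDA at −78 °C would eliminate HCl and metalate to lithium 4-methoxybuta-1,3-diyn-1-ide F7. ZnBr2 would give (4-methoxybuta-1,3-diyn-1-yl)zinc bromide F8, and a second Negishi coupling with 4-iodoanisole under Pd(PPh3)4 would give 13.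

3. Step 9. What may go wrong:
   - electrophilic activation of the alkyne by divalent palladium may invite attack by the flanking acetoxy or methoxy oxygen (cyclisation with loss of acetyl or methyl) instead of oxygen transfer from DMSO;
   - the acetate may be lost at the reaction temperature.

   The fallback avoids electrophilic activation of the triple bond altogether. It sets out from alkyne acetate 19 and comes back at diketone 20. Semi-hydrogenation (H2, Pd/CaCO3 poisoned with Pb(OAc)2, quinoline) would give 5-methoxy-6-[(Z)-2-(4-methoxyphenyl)ethenyl]-2,2-dimethylchroman-7-yl acetate F9. Dihydroxylation with catalytic OsO4 and N-methylmorpholine N-oxide would give 6-[1,2-dihydroxy-2-(4-methoxyphenyl)ethyl]-5-methoxy-2,2-dimethylchroman-7-yl acetate F10 (racemic, relative configuration from syn addition to the Z alkene). Swern oxidation (oxalyl chloride, DMSO, Et3N, −78 °C) of both carbinols would give 20.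

**Further compounds**

F1 | step 7 | 5-methylhex-4-enoyl chloride | CC(C)=CCCC(=O)Cl
F2 | step 7 | 3-ethoxy-4-(3-methylbut-2-en-1-yl)cyclobut-2-en-1-one (racemic) | CCOC1=CC(=O)C1CC=C(C)C
F3 | step 7 | 2-(3-methylbut-2-en-1-yl)cyclobutane-1,3-dione, drawn as its enol 3-hydroxy-2-(3-methylbut-2-en-1-yl)cyclobut-2-en-1-one | CC(C)=CCC1=C(O)CC1=O
F4 | step 7 | 3,3-dimethyl-2-oxabicyclo[4.2.0]oct-1(6)-en-7-one | CC1(C)CCC2=C(CC2=O)O1
F5 | step 6 | (methoxyethynyl)zinc chloride | COC#C[Zn]Cl
F6 | step 6 | (E)-1-chloro-4-methoxybut-1-en-3-yne | COC#C/C=C/Cl
F7 | step 6 | lithium 4-methoxybuta-1,3-diyn-1-ide | [Li]C#CC#COC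
F8 | step 6 | (4-methoxybuta-1,3-diyn-1-yl)zinc bromide | COC#CC#C[Zn]Br
F9 | step 9 | 5-methoxy-6-[(Z)-2-(4-methoxyphenyl)ethenyl]-2,2-dimethylchroman-7-yl acetate | COc1ccc(/C=C\c2c(OC(C)=O)cc3OC(C)(C)CCc3c2OC)cc1
F10 | step 9 | 6-[1,2-dihydroxy-2-(4-methoxyphenyl)ethyl]-5-methoxy-2,2-dimethylchroman-7-yl acetate (racemic, syn addition product of the Z alkene; one enantiomer drawn) | COc1ccc([C@H](O)[C@H](O)c2c(OC(C)=O)cc3OC(C)(C)CCc3c2OC)cc1
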